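## Retrosynthetic overview

1. Target 36 comes from acid 35, alcohol 34 and silyl ether 33; C1 is carried as CH2OSi until the end.
2. 33 is cut at C8–C9: B-alkyl Suzuki–Miyaura coupling of the 9-BBN adduct of vinyl dioxane 31 with E-vinyl iodide 17.
3. 31 (1,2-dioxane, C6 stereocentre) comes from a palladium-catalysed oxidative peroxy-cyclization of hydroperoxide 30. 30 comes from SN2 inversion of anti alcohol 27, made by Felkin reduction of ketone 26 from (S)-Roche ester 22 and homoallyl bromide 21.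
4. 17 comes from Zr-catalysed carboalumination/iodination of alkyne 14, made by Stork–Danheiser transposition of vinylogous ester 9 with the Grignard reagent from bromide 4.
5. Ring order: the carbocycle first (Michael/Claisen annulation to dione 8, step 3), then the 1,2-dioxane (step 18); the halves are joined in step 19.

Assumption: compounds 1, 5, 6, 18 and 22 are taken as purchased. Locants C1–C13 in the text follow the target chain (C1 ester carbon, C3 and C6 the dioxane carbons, C9=C10 the chain alkene, C13 the ring carbon that carries the chain).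

## Route

Step 1
Reactants: 1 but-3-yn-1-ol
Product: 3 4-(trimethylsilyl)but-3-yn-1-ol, via bis-silyl ether 2 (not isolated)
Conditions: n-BuLi (2.2 equiv), THF, −78 °C; Me3SiCl (2.2 equiv), −78 °C → rt; then 1 M HCl, rt
Reagents that add atoms: chlorotrimethylsilane (C[Si](C)(C)Cl)
Why: Double deprotonation and C,O-bis-silylation, after which aqueous acid cleaves only the Si–O bond (alkyne protection).

Step 2
Reactants: 3 4-(trimethylsilyl)but-3-yn-1-ol
Product: 4 (4-bromobut-1-yn-1-yl)trimethylsilane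
Conditions: CBr4, PPh3, CH2Cl2, 0 °C → rt
Reagents that add atoms: tetrabromomethane (BrC(Br)(Br)Br)
Why: Appel bromination of an unhindered primary alcohol.

Step 3
Reactants: 5 2-methylpentan-3-one; 6 methyl acrylate
Product: 8 2,4,4-trimethylcyclohexane-1,3-dione, via Michael adduct 7 (not isolated)
Conditions: NaOMe (1.1 equiv), MeOH/toluene, 0 °C → reflux; then aq. HCl
Reagents that add atoms: none
Why: Michael addition of the isopropyl-side enolate to the acrylate, then intramolecular Claisen (Dieckmann-type) acylation; the sequence is pulled forward by deprotonation of the 2-methyl-1,3-dione and builds the carbocycle.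

Step 4
Reactants: 8 2,4,4-trimethylcyclohexane-1,3-dione
Product: 9 3-isobutoxy-2,6,6-trimethylcyclohex-2-en-1-one
Conditions: i-BuOH, p-TsOH (cat.), toluene, reflux (Dean–Stark)
Reagents that add atoms: 2-methylpropan-1-ol (CC(C)CO)
Why: Acid-catalysed enol etherification occurs at the less hindered carbonyl (remote from the gem-dimethyl group), leaving the neopentyl carbonyl free for step 5.

Step 5
Reactants: 9 3-isobutoxy-2,6,6-trimethylcyclohex-2-en-1-one; 4 (4-bromobut-1-yn-1-yl)trimethylsilane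
Product: 12 2,4,4-trimethyl-3-[4-(trimethylsilyl)but-3-yn-1-yl]cyclohex-2-en-1-one, via Grignard reagent 10 (not isolated), via tertiary carbinol 11 (not isolated)
Conditions: 4, Mg, THF, rt; then 9, CeCl3, THF, −78 → 0 °C; then 2 M HCl, THF, rt
Reagents that add atoms: water (O)
Why: Stork–Danheiser alkylative carbonyl transposition: organocerium 1,2-addition to the hindered carbonyl, then acid hydrolysis of the enol ether and dehydration place the chain on the carbon next to the gem-dimethyl group.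

Step 6
Reactants: 12 2,4,4-trimethyl-3-[4-(trimethylsilyl)but-3-yn-1-yl]cyclohex-2-en-1-one
Product: 13 3-(but-3-yn-1-yl)-2,4,4-trimethylcyclohex-2-en-1-one
Conditions: K2CO3 (cat.), MeOH, rt
Reagents that add atoms: none
Why: Base-catalysed protodesilylation of the alkynylsilane; the enone is inert.

Step 7
Reactants: 13 3-(but-3-yn-1-yl)-2,4,4-trimethylcyclohex-2-en-1-one
Product: 14 3-(but-3-yn-1-yl)-2,4,4-trimethylcyclohex-2-en-1-ol (racemic)
Conditions: NaBH4, CeCl3·7H2O, MeOH, 0 °C
Reagents that add atoms: none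
Why: Luche 1,2-reduction masks the ketone, which would not survive AlMe3; the carbinol centre is racemic and is removed again in step 9.

Step 8
Reactants: 14 3-(but-3-yn-1-yl)-2,4,4-trimethylcyclohex-2-en-1-ol
Product: 16 (E)-3-(4-iodo-3-methylbut-3-en-1-yl)-2,4,4-trimethylcyclohex-2-en-1-ol, via alkenylalane 15 (not isolated)
Conditions: AlMe3 (3.5 equiv), Cp2ZrCl2 (25 mol %), CH2Cl2, 0 °C → rt; then I2, THF, −30 °C; aq. Na2S2O3/potassium sodium tartrate work-up
Reagents that add atoms: trimethylaluminium (C[Al](C)C); iodine (II)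
Why: Negishi zirconium-catalysed carboalumination adds Me and Al syn across the terminal alkyne (Me to the internal carbon), and iodinolysis with retention gives the E vinyl iodide.

Step 9
Reactants: 16 (E)-3-(4-iodo-3-methylbut-3-en-1-yl)-2,4,4-trimethylcyclohex-2-en-1-ol
Product: 17 (E)-3-(4-iodo-3-methylbut-3-en-1-yl)-2,4,4-trimethylcyclohex-2-en-1-one
Conditions: Dess–Martin periodinane, CH2Cl2, rt
Reagents that add atoms: none
Why: Dess–Martin oxidation of the allylic alcohol restores the enone without touching the vinyl iodide.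

Step 10
Reactants: 18 1-(1-methylcyclopropyl)ethan-1-one
Product: 19 1-(1-methylcyclopropyl)ethan-1-ol (racemic)
Conditions: NaBH4, MeOH, 0 °C
Reagents that add atoms: none
Why: Simple borohydride reduction; the carbinol centre is lost in step 11.

Step 11
Reactants: 19 1-(1-methylcyclopropyl)ethan-1-ol
Product: 21 (E)-5-bromo-3-methylpent-2-ene, via cyclopropylcarbinyl bromide 20 (not isolated)
Conditions: PBr3, LiBr, 2,4,6-collidine, Et2O, −40 → 0 °C; then ZnBr2, Et2O, 0 °C
Reagents that add atoms: phosphorus tribromide (BrP(Br)Br)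
Why: Julia–Johnson cyclopropylcarbinyl-to-homoallyl rearrangement, which gives the E trisubstituted homoallylic bromide with high selectivity (any Z isomer converges later, since this alkene geometry is erased in step 18).

Step 12
Reactants: 22 methyl (S)-3-hydroxy-2-methylpropanoate
Product: 23 methyl (S)-3-[(tert-butyldiphenylsilyl)oxy]-2-methylpropanoate
Conditions: t-BuPh2SiCl, imidazole, CH2Cl2, rt
Reagents that add atoms: tert-butyl(chloro)diphenylsilane (CC(C)(C)[Si](Cl)(c1ccccc1)c1ccccc1)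
Why: Standard silylation; the Roche ester supplies the C2 stereocentre and the bulky, non-chelating silyl ether is needed for step 15.

Step 13
Reactants: 23 methyl (S)-3-[(tert-butyldiphenylsilyl)oxy]-2-methylpropanoate
Product: 24 (S)-3-[(tert-butyldiphenylsilyl)oxy]-N-methoxy-N,2-dimethylpropanamide
Conditions: MeNH(OMe)·HCl, i-PrMgCl, THF, −20 °C
Reagents that add atoms: N,O-dimethylhydroxylamine hydrochloride (CNOC.Cl)
Why: Weinreb amide formation through the chloromagnesium amide, which proceeds without epimerising the α-stereocentre.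

Step 14
Reactants: 24 (S)-3-[(tert-butyldiphenylsilyl)oxy]-N-methoxy-N,2-dimethylpropanamide; 21 (E)-5-bromo-3-methylpent-2-ene
Product: 26 (S,E)-1-[(tert-butyldiphenylsilyl)oxy]-2,6-dimethyloct-6-en-3-one, via Grignard reagent 25 (not isolated)
Conditions: 21, Mg, THF; then 24, THF, 0 °C; aq. NH4Cl
Reagents that add atoms: none
Why: Weinreb ketone synthesis; the stable magnesium chelate prevents over-addition and forms the C3–C4 bond.

Step 15
Reactants: 26 (S,E)-1-[(tert-butyldiphenylsilyl)oxy]-2,6-dimethyloct-6-en-3-one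
Product: 27 (2S,3R,E)-1-[(tert-butyldiphenylsilyl)oxy]-2,6-dimethyloct-6-en-3-ol
Conditions: LiBH(s-Bu)3, THF, −78 °C; then NaOH, H2O2, 0 °C
Reagents that add atoms: none
Why: Felkin–Anh reduction by a bulky, non-chelating hydride (CH2OSi as the large group) should give the 2,3-anti (3R) alcohol, expected dr about 8–10:1, with the minor epimer removed by chromatography.

Step 16
Reactants: 27 (2S,3R,E)-1-[(tert-butyldiphenylsilyl)oxy]-2,6-dimethyloct-6-en-3-ol
Product: 29 tert-butyl{[(2S,3S,E)-3-[(2-methoxypropan-2-yl)peroxy]-2,6-dimethyloct-6-en-1-yl]oxy}diphenylsilane, via triflate 28 (not isolated)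
Conditions: Tf2O, 2,6-lutidine, CH2Cl2, −78 °C; then MeOC(Me)2OOH, KOt-Bu, THF, −78 → 0 °C
Reagents that add atoms: 2-methoxypropan-2-yl hydroperoxide (COC(C)(C)OO)
Why: SN2 displacement of the secondary triflate by the alkylperoxide anion inverts C3 (3R to 3S), which makes the C3–O bond syn to the C2 methyl as in the target.

Step 17
Reactants: 29 tert-butyl{[(2S,3S,E)-3-[(2-methoxypropan-2-yl)peroxy]-2,6-dimethyloct-6-en-1-yl]oxy}diphenylsilane
Product: 30 tert-butyl{[(2S,3S,E)-3-hydroperoxy-2,6-dimethyloct-6-en-1-yl]oxy}diphenylsilane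
Conditions: AcOH/THF/H2O (4:2:1), rt
Reagents that add atoms: none
Why: Mild acid hydrolysis of the monoperoxyketal frees the hydroperoxide; the silyl ether and the alkene are untouched.

Step 18
Reactants: 30 tert-butyl{[(2S,3S,E)-3-hydroperoxy-2,6-dimethyloct-6-en-1-yl]oxy}diphenylsilane
Product: 31 tert-butyl{(S)-2-[(3S,6S)-6-ethenyl-6-methyl-1,2-dioxan-3-yl]propoxy}diphenylsilane
Conditions: Pd(OCOCF3)2 (10 mol %), pyridine (40 mol %), 1,4-benzoquinone (1.5 equiv), 3 Å MS, toluene, 40 °C
Reagents that add atoms: none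
Why: Proposed new method: a Wacker-type oxidative peroxy-cyclization of a secondary hydroperoxide onto a trisubstituted alkene; divalent palladium activates C6=C7, the hydroperoxide oxygen adds 6-exo to the more substituted C6, the C7–Pd alkyl can β-hydride-eliminate only toward the C8 methyl (C6 is now quaternary) to release the vinyl group, and benzoquinone reoxidises zerovalent palladium; C6 is set in a chair-like transition state with the C3 side chain equatorial and the bulky palladium-bound alkene arm pseudo-equatorial, so the C6 methyl is axial (one syn-axial C4–H only, the other 1,3-partner being ring oxygen), which gives the (3S,6S) isomer with side chain and methyl cis (the C6 epimer, if formed, is removed by chromatography); the closest known reaction types are the palladium-catalysed oxidative cyclization of unsaturated tertiary hydroperoxides onto 1,2-disubstituted alkenes to 3-alkenyl-1,2-dioxanes and Wacker cyclizations of alcohols and phenols onto trisubstituted alkenes that create vinyl-bearing tetrasubstituted C–O centres, neither shown for a secondary hydroperoxide forming a fully substituted peroxy carbon.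

Step 19
Reactants: 31 tert-butyl{(S)-2-[(3S,6S)-6-ethenyl-6-methyl-1,2-dioxan-3-yl]propoxy}diphenylsilane; 17 (E)-3-(4-iodo-3-methylbut-3-en-1-yl)-2,4,4-trimethylcyclohex-2-en-1-one
Product: 33 tert-butyl{(S)-2-[(3S,6R)-6-methyl-6-{(E)-4-methyl-6-(2,6,6-trimethyl-3-oxocyclohex-1-en-1-yl)hex-3-en-1-yl}-1,2-dioxan-3-yl]propoxy}diphenylsilane, via alkylborane 32 (not isolated)
Conditions: 9-BBN-H, THF, 0 °C → rt; then 17, Pd(dppf)Cl2 (5 mol %), AsPh3, Cs2CO3, DMF/H2O, rt
Reagents that add atoms: none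
Why: Anti-Markovnikov hydroboration of the only alkene of 31, then B-alkyl Suzuki–Miyaura coupling (oxidative addition of zerovalent palladium into the C–I bond with retention, base-assisted alkyl transmetalation, reductive elimination) forms C8–C9 with the E geometry kept; no stereocentre is touched and dialkyl peroxides tolerate hydroboration and zerovalent-palladium couplings at room temperature.

Step 20
Reactants: 33 tert-butyl{(S)-2-[(3S,6R)-6-methyl-6-{(E)-4-methyl-6-(2,6,6-trimethyl-3-oxocyclohex-1-en-1-yl)hex-3-en-1-yl}-1,2-dioxan-3-yl]propoxy}diphenylsilane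
Product: 34 (S)-2-[(3S,6R)-6-methyl-6-{(E)-4-methyl-6-(2,6,6-trimethyl-3-oxocyclohex-1-en-1-yl)hex-3-en-1-yl}-1,2-dioxan-3-yl]propan-1-ol
Conditions: HF·pyridine, pyridine/THF, 0 °C → rt
Reagents that add atoms: none
Why: Fluoride-mediated desilylation under buffered, non-basic conditions avoids base-induced Kornblum–DeLaMare cleavage at C3–H.

Step 21
Reactants: 34 (S)-2-[(3S,6R)-6-methyl-6-{(E)-4-methyl-6-(2,6,6-trimethyl-3-oxocyclohex-1-en-1-yl)hex-3-en-1-yl}-1,2-dioxan-3-yl]propan-1-ol
Product: 35 (R)-2-[(3S,6R)-6-methyl-6-{(E)-4-methyl-6-(2,6,6-trimethyl-3-oxocyclohex-1-en-1-yl)hex-3-en-1-yl}-1,2-dioxan-3-yl]propanoic acid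
Conditions: TEMPO (20 mol %), PhI(OAc)2 (2.5 equiv), MeCN/pH 7 phosphate buffer, rt
Reagents that add atoms: water (O)
Why: Oxoammonium (TEMPO) oxidation of the primary alcohol through the aldehyde hydrate to the acid under neutral conditions, which limits β-elimination and C2 epimerisation and leaves the alkenes and the peroxide intact.

Step 22
Reactants: 35 (R)-2-[(3S,6R)-6-methyl-6-{(E)-4-methyl-6-(2,6,6-trimethyl-3-oxocyclohex-1-en-1-yl)hex-3-en-1-yl}-1,2-dioxan-3-yl]propanoic acid
Product: 36 methyl (R)-2-[(3S,6R)-6-methyl-6-{(E)-4-methyl-6-(2,6,6-trimethyl-3-oxocyclohex-1-en-1-yl)hex-3-en-1-yl}-1,2-dioxan-3-yl]propanoate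
Conditions: Me3SiCHN2, MeOH/toluene, 0 °C
Reagents that add atoms: (trimethylsilyl)diazomethane (C[Si](C)(C)C=[N+]=[N-])
Why: Neutral O-methylation of the acid by the diazoalkane; no base is present, so C2 and the peroxide are safe.

## Compound list

1 | but-3-yn-1-ol | C#CCCO | starting material
2 | trimethyl{[4-(trimethylsilyl)but-3-yn-1-yl]oxy}silane | C[Si](C)(C)C#CCCO[Si](C)(C)C | intermediate
3 | 4-(trimethylsilyl)but-3-yn-1-ol | C[Si](C)(C)C#CCCO | intermediate
4 | (4-bromobut-1-yn-1-yl)trimethylsilane | C[Si](C)(C)C#CCCBr | intermediate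
5 | 2-methylpentan-3-one | CCC(=O)C(C)C | starting material
6 | methyl acrylate | C=CC(=O)OC | starting material
7 | methyl 4,4-dimethyl-5-oxoheptanoate | CCC(=O)C(C)(C)CCC(=O)OC | intermediate
8 | 2,4,4-trimethylcyclohexane-1,3-dione | CC1C(=O)CCC(C)(C)C1=O | intermediate
9 | 3-isobutoxy-2,6,6-trimethylcyclohex-2-en-1-one | CC1=C(OCC(C)C)CCC(C)(C)C1=O | intermediate
10 | [4-(trimethylsilyl)but-3-yn-1-yl]magnesium bromide | C[Si](C)(C)C#CCC[Mg]Br | intermediate
11 | 3-isobutoxy-2,6,6-trimethyl-1-[4-(trimethylsilyl)but-3-yn-1-yl]cyclohex-2-en-1-ol (racemic) | CC1=C(OCC(C)C)CCC(C)(C)C1(O)CCC#C[Si](C)(C)C | intermediate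
12 | 2,4,4-trimethyl-3-[4-(trimethylsilyl)but-3-yn-1-yl]cyclohex-2-en-1-one | CC1=C(CCC#C[Si](C)(C)C)C(C)(C)CCC1=O | intermediate
13 | 3-(but-3-yn-1-yl)-2,4,4-trimethylcyclohex-2-en-1-one | CC1=C(CCC#C)C(C)(C)CCC1=O | intermediate
14 | 3-(but-3-yn-1-yl)-2,4,4-trimethylcyclohex-2-en-1-ol (racemic) | CC1=C(CCC#C)C(C)(C)CCC1O | intermediate
15 | (E)-alkenylalane: dimethylalumanyl on C9 and O-dimethylalumanyl alkoxide of 16 | C[Al](C)/C=C(\C)CCC1=C(C)C(O[Al](C)C)CCC1(C)C | intermediate
16 | (E)-3-(4-iodo-3-methylbut-3-en-1-yl)-2,4,4-trimethylcyclohex-2-en-1-ol (racemic) | CC1=C(CC/C(C)=C/I)C(C)(C)CCC1O | intermediate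
17 | (E)-3-(4-iodo-3-methylbut-3-en-1-yl)-2,4,4-trimethylcyclohex-2-en-1-one | CC1=C(CC/C(C)=C/I)C(C)(C)CCC1=O | intermediate
18 | 1-(1-methylcyclopropyl)ethan-1-one | CC(=O)C1(C)CC1 | starting material
19 | 1-(1-methylcyclopropyl)ethan-1-ol (racemic) | CC(O)C1(C)CC1 | intermediate
20 | 1-(1-bromoethyl)-1-methylcyclopropane | CC(Br)C1(C)CC1 | intermediate
21 | (E)-5-bromo-3-methylpent-2-ene | C/C=C(\C)CCBr | intermediate
22 | methyl (S)-3-hydroxy-2-methylpropanoate | OC[C@H](C)C(=O)OC | starting material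
23 | methyl (S)-3-[(tert-butyldiphenylsilyl)oxy]-2-methylpropanoate | CC(C)(C)[Si](c1ccccc1)(c1ccccc1)OC[C@H](C)C(=O)OC | intermediate
24 | (S)-3-[(tert-butyldiphenylsilyl)oxy]-N-methoxy-N,2-dimethylpropanamide | CC(C)(C)[Si](c1ccccc1)(c1ccccc1)OC[C@H](C)C(=O)N(C)OC | intermediate
25 | [(E)-3-methylpent-3-en-1-yl]magnesium bromide | C/C=C(\C)CC[Mg]Br | intermediate
26 | (S,E)-1-[(tert-butyldiphenylsilyl)oxy]-2,6-dimethyloct-6-en-3-one | CC(C)(C)[Si](c1ccccc1)(c1ccccc1)OC[C@H](C)C(=O)CC/C(C)=C/C | intermediate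
27 | (2S,3R,E)-1-[(tert-butyldiphenylsilyl)oxy]-2,6-dimethyloct-6-en-3-ol | CC(C)(C)[Si](c1ccccc1)(c1ccccc1)OC[C@H](C)[C@H](O)CC/C(C)=C/C | intermediate
28 | (2S,3R,E)-1-[(tert-butyldiphenylsilyl)oxy]-2,6-dimethyloct-6-en-3-yl trifluoromethanesulfonate | CC(C)(C)[Si](c1ccccc1)(c1ccccc1)OC[C@H](C)[C@H](OS(=O)(=O)C(F)(F)F)CC/C(C)=C/C | intermediate
29 | tert-butyl{[(2S,3S,E)-3-[(2-methoxypropan-2-yl)peroxy]-2,6-dimethyloct-6-en-1-yl]oxy}diphenylsilane | CC(C)(C)[Si](c1ccccc1)(c1ccccc1)OC[C@H](C)[C@@H](OOC(C)(C)OC)CC/C(C)=C/C | intermediate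
30 | tert-butyl{[(2S,3S,E)-3-hydroperoxy-2,6-dimethyloct-6-en-1-yl]oxy}diphenylsilane | CC(C)(C)[Si](c1ccccc1)(c1ccccc1)OC[C@H](C)[C@@H](OO)CC/C(C)=C/C | intermediate
31 | tert-butyl{(S)-2-[(3S,6S)-6-ethenyl-6-methyl-1,2-dioxan-3-yl]propoxy}diphenylsilane | CC(C)(C)[Si](c1ccccc1)(c1ccccc1)OC[C@H](C)[C@@H]2CC[C@@](C)(C=C)OO2 | intermediate
32 | tert-butyl{(S)-2-[(3S,6R)-6-[2-(9-borabicyclo[3.3.1]nonan-9-yl)ethyl]-6-methyl-1,2-dioxan-3-yl]propoxy}diphenylsilane | CC(C)(C)[Si](c1ccccc1)(c1ccccc1)OC[C@H](C)[C@@H]2CC[C@@](C)(CCB3C4CCCC3CCC4)OO2 | intermediate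
33 | tert-butyl{(S)-2-[(3S,6R)-6-methyl-6-{(E)-4-methyl-6-(2,6,6-trimethyl-3-oxocyclohex-1-en-1-yl)hex-3-en-1-yl}-1,2-dioxan-3-yl]propoxy}diphenylsilane | CC(C)(C)[Si](c1ccccc1)(c1ccccc1)OC[C@H](C)[C@@H]2CC[C@@](C)(CC/C=C(\C)CCC3=C(C)C(=O)CCC3(C)C)OO2 | intermediate
34 | (S)-2-[(3S,6R)-6-methyl-6-{(E)-4-methyl-6-(2,6,6-trimethyl-3-oxocyclohex-1-en-1-yl)hex-3-en-1-yl}-1,2-dioxan-3-yl]propan-1-ol | OC[C@H](C)[C@@H]1CC[C@@](C)(CC/C=C(\C)CCC2=C(C)C(=O)CCC2(C)C)OO1 | intermediate
35 | (R)-2-[(3S,6R)-6-methyl-6-{(E)-4-methyl-6-(2,6,6-trimethyl-3-oxocyclohex-1-en-1-yl)hex-3-en-1-yl}-1,2-dioxan-3-yl]propanoic acid | OC(=O)[C@H](C)[C@@H]1CC[C@@](C)(CC/C=C(\C)CCC2=C(C)C(=O)CCC2(C)C)OO1 | intermediate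
36 | methyl (R)-2-[(3S,6R)-6-methyl-6-{(E)-4-methyl-6-(2,6,6-trimethyl-3-oxocyclohex-1-en-1-yl)hex-3-en-1-yl}-1,2-dioxan-3-yl]propanoate | COC(=O)[C@H](C)[C@@H]1CC[C@@](C)(CC/C=C(\C)CCC2=C(C)C(=O)CCC2(C)C)OO1 | target

## Step count and risks

Total step count: 22.
Longest linear sequence: 11 steps (steps 12–22 from 22). The other branches are equally long: steps 10, 11, 14–22 from 18; steps 3–9 and 19–22 from 5 and 6; steps 1, 2, 5–9 and 19–22 from 1.

Steps most likely to fail:

Step 18 (the new reaction). A secondary hydroperoxide may be dehydrated to the C3 ketone or lose its O–O bond at palladium, and the C6 selectivity rests on a transition-state argument only. The fallback sets out from 30 and comes back at 31, and uses classical cycloperoxymercuration. Hg(OAc)2 in CH2Cl2 (cat. HClO4, 0 °C) adds the hydroperoxide oxygen and divalent mercury across C6=C7 in the Markovnikov 6-exo sense. Anion exchange with aqueous KBr gives the organomercurial tert-butyl{(S)-2-[(3S,6S)-6-[1-(bromomercurio)ethyl]-6-methyl-1,2-dioxan-3-yl]propoxy}diphenylsilane F1; the C6 epimers are separated here and the C7 epimers are carried as a mixture. Brominolysis (Br2, pyridine, CH2Cl2, 0 °C) gives the β-bromo peroxide tert-butyl{(S)-2-[(3S,6S)-6-(1-bromoethyl)-6-methyl-1,2-dioxan-3-yl]propoxy}diphenylsilane F2. E2 dehydrobromination with DBU (toluene, 80 °C) can run only toward the C8 methyl and gives 31.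

Step 16. The triflate is secondary and β-branched, so E2 elimination or cationic participation of the C6=C7 alkene can compete with substitution. The fallback sets out from 27 and comes back at 31, and swaps the roles of nucleophile and electrophile so that the C3–O bond is closed intramolecularly. MsCl/Et3N (CH2Cl2, 0 °C) gives (2S,3R,E)-1-[(tert-butyldiphenylsilyl)oxy]-2,6-dimethyloct-6-en-3-yl methanesulfonate F3. A Schenck ene reaction with singlet oxygen (O2, tetraphenylporphyrin, visible light, CH2Cl2, 0 °C) gives the tertiary allylic hydroperoxide (2S,3R)-1-[(tert-butyldiphenylsilyl)oxy]-6-hydroperoxy-2,6-dimethyloct-7-en-3-yl methanesulfonate F4 as both C6 epimers; the regioisomeric secondary hydroperoxide is removed by chromatography. KOt-Bu/18-crown-6 (THF, 0 °C) then closes the ring by 6-exo SN2 with inversion at C3. This gives 31 and its C6 epimer, which are separated; the sequence is unselective at C6 but uses only known chemistry.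

Step 19. The alkylborane and the aqueous base must coexist with the dialkyl peroxide; reduction of the O–O bond or base-induced cleavage at C3–H would ruin the coupling. The fallback sets out from 31 and comes back at 33, and replaces the boron/base coupling by a base-free Negishi coupling. 31 is hydroborated as before (32) and oxidised with NaBO3·4H2O to tert-butyl{(S)-2-[(3S,6S)-6-(2-hydroxyethyl)-6-methyl-1,2-dioxan-3-yl]propoxy}diphenylsilane F5. I2/PPh3/imidazole (CH2Cl2, 0 °C) gives tert-butyl{(S)-2-[(3S,6S)-6-(2-iodoethyl)-6-methyl-1,2-dioxan-3-yl]propoxy}diphenylsilane F6. Zinc insertion (Zn dust, LiCl, THF, rt) gives tert-butyl{(S)-2-[(3S,6S)-6-[2-(iodozincio)ethyl]-6-methyl-1,2-dioxan-3-yl]propoxy}diphenylsilane F7, which is coupled with 17 under Pd(PPh3)4 catalysis (THF/DMA, rt) to give 33.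

Further compounds

F1 | step 18 | tert-butyl{(S)-2-[(3S,6S)-6-[1-(bromomercurio)ethyl]-6-methyl-1,2-dioxan-3-yl]propoxy}diphenylsilane (C7 epimers) | CC(C)(C)[Si](c1ccccc1)(c1ccccc1)OC[C@H](C)[C@@H]2CC[C@@](C)(C(C)[Hg]Br)OO2
F2 | step 18 | tert-butyl{(S)-2-[(3S,6S)-6-(1-bromoethyl)-6-methyl-1,2-dioxan-3-yl]propoxy}diphenylsilane (C7 epimers) | CC(C)(C)[Si](c1ccccc1)(c1ccccc1)OC[C@H](C)[C@@H]2CC[C@@](C)(C(C)Br)OO2
F3 | step 16 | (2S,3R,E)-1-[(tert-butyldiphenylsilyl)oxy]-2,6-dimethyloct-6-en-3-yl methanesulfonate | CC(C)(C)[Si](c1ccccc1)(c1ccccc1)OC[C@H](C)[C@H](OS(C)(=O)=O)CC/C(C)=C/C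
F4 | step 16 | (2S,3R)-1-[(tert-butyldiphenylsilyl)oxy]-6-hydroperoxy-2,6-dimethyloct-7-en-3-yl methanesulfonate (C6 epimers) | CC(C)(C)[Si](c1ccccc1)(c1ccccc1)OC[C@H](C)[C@H](OS(C)(=O)=O)CCC(C)(OO)C=C
F5 | step 19 | tert-butyl{(S)-2-[(3S,6S)-6-(2-hydroxyethyl)-6-methyl-1,2-dioxan-3-yl]propoxy}diphenylsilane | CC(C)(C)[Si](c1ccccc1)(c1ccccc1)OC[C@H](C)[C@@H]2CC[C@@](C)(CCO)OO2
F6 | step 19 | tert-butyl{(S)-2-[(3S,6S)-6-(2-iodoethyl)-6-methyl-1,2-dioxan-3-yl]propoxy}diphenylsilane | CC(C)(C)[Si](c1ccccc1)(c1ccccc1)OC[C@H](C)[C@@H]2CC[C@@](C)(CCI)OO2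
F7 | step 19 | tert-butyl{(S)-2-[(3S,6S)-6-[2-(iodozincio)ethyl]-6-methyl-1,2-dioxan-3-yl]propoxy}diphenylsilane | CC(C)(C)[Si](c1ccccc1)(c1ccccc1)OC[C@H](C)[C@@H]2CC[C@@](C)(CC[Zn]I)OO2
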